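**Retrosynthetic overview**

1. C11–C12 is the last bond: a cyclic peroxycarbenium ion, released by acetolysis of a 2,3,5-trioxabicyclo[2.2.2]octane, is captured by a tethered (Z)-vinylsilane; this closes the 14-membered carbocycle and installs the C7 acetate.
2. The peroxide comes from ring expansion of the C7–C8 cis-epoxide: H2O2 and the C11 acetal carbon are inserted into the C8–O bond (oxirane → bridged 1,2,4-trioxane, which already holds the 1,2-dioxane).
3. C1–C2 and the cis α-methylene lactone: asymmetric Nozaki–Hiyama–Kishi allylation/lactonisation joining enal 14 (fragment A) and allylic bromide 22 (fragment B).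
4. Fragment A: two carbocuprations (propyne, methyl but-2-ynoate) and a Shi epoxidation. Fragment B: trans-hydrosilylation of but-2-yn-1-ol, propiolate coupling, hydroalumination/CH2O.
5. Ring order: oxirane → γ-lactone → trioxabicycle (1,2-dioxane) → 14-membered carbocycle.

Assumption: C1–C17 are cembrane locants (C1 ring-fusion CH, C2 lactone CH–O, C7 CH–OAc, C8/C11 peroxide carbons, C15–C17 methylene-lactone carbons); the target is read as (1S,2S,3E,7R,8R,11S,12Z).

**Route**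

Step 1
Reactants: 1 2-(2-bromoethyl)-1,3-dioxolane; 2 propyne; 3 oxirane
Product: 6 (3Z)-6-(1,3-dioxolan-2-yl)-4-methylhex-3-en-1-ol, via Grignard reagent 4 (not isolated), via alkenylcopper 5 (not isolated)
Conditions: Mg, THF, 25 °C; CuBr·SMe2, Et2O/Me2S, −45 °C; 2, −25 °C; LiC≡CPr, HMPA, then 3, −40 → −20 °C; H2O
Reagents that add atoms: none
Why: Normant carbocupration adds the alkyl group of 4 and copper syn across propyne (alkyl to the internal carbon) and the derived alkenyl(alkynyl)cuprate opens oxirane with retention, so the Z trisubstituted C7=C8 alkene (C6 cis to C9) is fixed.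

Step 2
Reactants: 6 (3Z)-6-(1,3-dioxolan-2-yl)-4-methylhex-3-en-1-ol
Product: 7 2-[(3Z)-6-bromo-3-methylhex-3-en-1-yl]-1,3-dioxolane
Conditions: CBr4, PPh3, CH2Cl2, 0 °C
Reagents that add atoms: carbon tetrabromide, BrC(Br)(Br)Br
Why: Appel bromination is an SN2 displacement at the primary carbinol and leaves the Z alkene and the dioxolane untouched.

Step 3
Reactants: 7 2-[(3Z)-6-bromo-3-methylhex-3-en-1-yl]-1,3-dioxolane; 8 methyl but-2-ynoate
Product: 11 methyl (2E,6Z)-9-(1,3-dioxolan-2-yl)-3,7-dimethylnona-2,6-dienoate, via Grignard reagent 9 (not isolated), via vinylcopper adduct 10 (not isolated)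
Conditions: Mg, THF; CuBr·SMe2, THF/Me2S, −40 °C; 8, −78 °C; MeOH, −78 °C
Reagents that add atoms: none
Why: syn carbocupration of the ynoate (conjugate addition of the organocopper from 9 at −78 °C) and protonation with retention give only the 2E enoate, which is the C3=C4 geometry of the target.

Step 4
Reactants: 11 methyl (2E,6Z)-9-(1,3-dioxolan-2-yl)-3,7-dimethylnona-2,6-dienoate
Product: 12 methyl (2E)-5-[(2R,3S)-3-[2-(1,3-dioxolan-2-yl)ethyl]-3-methyloxiran-2-yl]-3-methylpent-2-enoate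
Conditions: D-fructose-derived Shi ketone (1,2:4,5-di-O-isopropylidene-β-D-erythro-2,3-hexodiulo-2,6-pyranose, 30 mol %), KHSO5 (as 2KHSO5·KHSO4·K2SO4), K2CO3, Bu4NHSO4, MeCN/dimethoxymethane/aq Na2B4O7, 0 °C
Reagents that add atoms: potassium peroxymonosulfate (KHSO5), [K+].[O-]S(=O)(=O)OO
Why: Shi asymmetric epoxidation: the chiral dioxirane attacks only the electron-rich Z trisubstituted alkene (the enoate is inert) through the spiro transition state, giving the cis epoxide with C7 R and C8 S.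

Step 5
Reactants: 12 methyl (2E)-5-[(2R,3S)-3-[2-(1,3-dioxolan-2-yl)ethyl]-3-methyloxiran-2-yl]-3-methylpent-2-enoate
Product: 13 (2E)-5-[(2R,3S)-3-[2-(1,3-dioxolan-2-yl)ethyl]-3-methyloxiran-2-yl]-3-methylpent-2-en-1-ol
Conditions: iBu2AlH (2.2 equiv), CH2Cl2, −78 °C; aq Rochelle salt
Reagents that add atoms: none
Why: DIBAL-H 1,2-reduction of the conjugated ester at −78 °C, a temperature at which the trisubstituted epoxide and the acetal are not attacked.

Step 6
Reactants: 13 (2E)-5-[(2R,3S)-3-[2-(1,3-dioxolan-2-yl)ethyl]-3-methyloxiran-2-yl]-3-methylpent-2-en-1-ol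
Product: 14 (2E)-5-[(2R,3S)-3-[2-(1,3-dioxolan-2-yl)ethyl]-3-methyloxiran-2-yl]-3-methylpent-2-enal
Conditions: MnO2, CH2Cl2, rt
Reagents that add atoms: none
Why: MnO2 oxidises only the allylic alcohol, under neutral conditions, to the E enal (allylic oxidation).

Step 7
Reactants: 15 but-2-yn-1-ol
Product: 16 (2Z)-3-(triethylsilyl)but-2-en-1-ol
Conditions: Et3SiH, [Cp*Ru(MeCN)3]PF6 (1 mol %), CH2Cl2, 0 °C → rt
Reagents that add atoms: triethylsilane, CC[SiH](CC)CC
Why: ruthenium-catalysed trans-hydrosilylation of the propargylic alcohol (Trost type) delivers H and Si anti with silicon on the carbon distal to OH, giving the Z vinylsilane with Si cis to CH2OH (the future C11/C14 cis relationship).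

Step 8
Reactants: 16 (2Z)-3-(triethylsilyl)but-2-en-1-ol
Product: 17 [(2Z)-4-bromobut-2-en-2-yl]triethylsilane
Conditions: CBr4, PPh3, CH2Cl2, 0 °C
Reagents that add atoms: carbon tetrabromide, BrC(Br)(Br)Br
Why: Appel bromination of the primary allylic alcohol (SN2) with the vinylsilane geometry unchanged.

Step 9
Reactants: 17 [(2Z)-4-bromobut-2-en-2-yl]triethylsilane; 18 methyl prop-2-ynoate
Product: 19 methyl (5Z)-6-(triethylsilyl)hept-5-en-2-ynoate
Conditions: CuI (10 mol %), NaI, K2CO3, DMF, rt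
Reagents that add atoms: none
Why: copper-catalysed coupling of the copper acetylide of 18 with the primary allylic bromide (SN2 at the unhindered terminus) gives the skipped enynoate without touching the alkene geometry.

Step 10
Reactants: 19 methyl (5Z)-6-(triethylsilyl)hept-5-en-2-ynoate
Product: 21 methyl (2Z,5Z)-2-(hydroxymethyl)-6-(triethylsilyl)hepta-2,5-dienoate, via vinylalane 20 (not isolated)
Conditions: iBu2AlH, HMPA, THF, 0 °C; then (CH2O)n, 0 °C → rt; H2O
Reagents that add atoms: formaldehyde (as paraformaldehyde), C=O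
Why: conjugate (1,4) hydroalumination of the ynoate by iBu2AlH–HMPA gives the α-alumino acrylate 20, which adds to formaldehyde at carbon (vinylalumination, a Baylis–Hillman-type product).

Step 11
Reactants: 21 methyl (2Z,5Z)-2-(hydroxymethyl)-6-(triethylsilyl)hepta-2,5-dienoate
Product: 22 methyl (2E,5Z)-2-(bromomethyl)-6-(triethylsilyl)hepta-2,5-dienoate
Conditions: CBr4, PPh3, CH2Cl2, −20 °C
Reagents that add atoms: carbon tetrabromide, BrC(Br)(Br)Br
Why: Appel bromination gives the allylic bromide, and any allylic transposition is harmless because both isomers give the same allylchromium species in step 12.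

Step 12
Reactants: 14 (2E)-5-[(2R,3S)-3-[2-(1,3-dioxolan-2-yl)ethyl]-3-methyloxiran-2-yl]-3-methylpent-2-enal; 22 methyl (2E,5Z)-2-(bromomethyl)-6-(triethylsilyl)hepta-2,5-dienoate
Product: 24 (4S,5S)-5-[(1E)-4-[(2R,3S)-3-[2-(1,3-dioxolan-2-yl)ethyl]-3-methyloxiran-2-yl]-2-methylbut-1-en-1-yl]-3-methylidene-4-[(2Z)-3-(triethylsilyl)but-2-en-1-yl]oxolan-2-one, via silyl ether 23 (not isolated)
Conditions: CrCl2 (10 mol %), C2-symmetric 3,6-di-tert-butyl-1,8-bis(4-isopropyl-4,5-dihydrooxazol-2-yl)-9H-carbazole (12 mol %, enantiomer chosen for the 4S,5S configuration of 24), Mn powder, Me3SiCl, iPr2NEt, THF, 0 °C → rt; then K2CO3 (cat.), MeOH, 0 °C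
Reagents that add atoms: none
Why: catalytic asymmetric Nozaki–Hiyama–Kishi 2-(alkoxycarbonyl)allylation followed by lactonisation: the allylchromium equilibrates to the ester-chelated Z form and adds through a chair transition state (syn adduct, cis lactone) while the carbazole bis(oxazoline) ligand directs attack on the Re face of the enal, setting C1 S and C2 S.

Step 13
Reactants: 24 (4S,5S)-5-[(1E)-4-[(2R,3S)-3-[2-(1,3-dioxolan-2-yl)ethyl]-3-methyloxiran-2-yl]-2-methylbut-1-en-1-yl]-3-methylidene-4-[(2Z)-3-(triethylsilyl)but-2-en-1-yl]oxolan-2-one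
Product: 26 (4S,5S)-5-[(1E)-2-methyl-4-[(1R,4S,6R)-1-methyl-2,3,5-trioxabicyclo[2.2.2]octan-6-yl]but-1-en-1-yl]-3-methylidene-4-[(2Z)-3-(triethylsilyl)but-2-en-1-yl]oxolan-2-one, via hydroxy hydroperoxide 25 (not isolated)
Conditions: H2O2 (anhydrous, Et2O), H3PMo12O40 (2 mol %), Et2O, 0 °C → rt; then camphorsulfonic acid (10 mol %), CH2Cl2, 4 Å MS, rt
Reagents that add atoms: hydrogen peroxide, OO
Why: ring expansion of the oxirane to a 1,2,4-trioxane: H3PMo12O40-catalysed perhydrolysis opens the epoxide at the tertiary carbon C8 with inversion (C8 becomes R, C7 stays R) and the hydroperoxide and the C7 hydroxyl then displace ethylene glycol from the C11 acetal (peroxyacetalisation), so O–O–C11 is inserted into the former C8–O bond and the bridged bicycle already contains the 1,2-dioxane.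

Step 14
Reactants: 26 (4S,5S)-5-[(1E)-2-methyl-4-[(1R,4S,6R)-1-methyl-2,3,5-trioxabicyclo[2.2.2]octan-6-yl]but-1-en-1-yl]-3-methylidene-4-[(2Z)-3-(triethylsilyl)but-2-en-1-yl]oxolan-2-one
Product: 28 (1S,2S,3E,7R,8R,11S,12Z)-7-acetoxy-8,11-epidioxycembra-3,12,15(17)-trien-16,2-olide (target), via anomeric acetate 27 (not isolated)
Conditions: Ac2O (1.5 equiv), Me3SiOTf (0.2 equiv), 2,6-di-tert-butyl-4-methylpyridine, CH2Cl2 (0.5 mM, slow addition), −78 → −30 °C
Reagents that add atoms: acetic anhydride, CC(=O)OC(C)=O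
Why: Proposed new method: Me3SiOTf/Ac2O acylates the ether oxygen of the trioxabicycle, the C11–O bond to C7–O ionises with help of the peroxide lone pair to a cyclic peroxycarbenium ion (resting as anomeric acetate 27), and the tethered (Z)-vinylsilane attacks it at its silicon-bearing carbon (β-silyl cation, loss of Et3Si+) to close the 14-membered ring with retention of the Z geometry; because the nucleophile is tied to C7 it reaches only the face of C11 that is cis to C7, which sets C11 S; the closest known reactions are Lewis-acid allylation of peroxycarbenium ions by allylsilanes and vinylsilane-terminated oxocarbenium cyclisations, whereas the vinylsilane/peroxycarbenium pairing and its use for macrocyclisation are new.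

**Compound list**

1 | 2-(2-bromoethyl)-1,3-dioxolane | BrCCC1OCCO1 | starting material
2 | propyne | CC#C | starting material
3 | oxirane | C1CO1 | starting material
4 | [2-(1,3-dioxolan-2-yl)ethyl]magnesium bromide | Br[Mg]CCC1OCCO1 | intermediate
5 | [(1Z)-4-(1,3-dioxolan-2-yl)-2-methylbut-1-en-1-yl]copper (MgBr2 complex) | [Cu]/C=C(/C)CCC1OCCO1 | intermediate
6 | (3Z)-6-(1,3-dioxolan-2-yl)-4-methylhex-3-en-1-ol | OCC/C=C(/C)CCC1OCCO1 | intermediate
7 | 2-[(3Z)-6-bromo-3-methylhex-3-en-1-yl]-1,3-dioxolane | BrCC/C=C(/C)CCC1OCCO1 | intermediate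
8 | methyl but-2-ynoate | CC#CC(=O)OC | starting material
9 | [(3Z)-6-(1,3-dioxolan-2-yl)-4-methylhex-3-en-1-yl]magnesium bromide | Br[Mg]CC/C=C(/C)CCC1OCCO1 | intermediate
10 | methyl (2Z,6Z)-2-cuprio-9-(1,3-dioxolan-2-yl)-3,7-dimethylnona-2,6-dienoate | COC(=O)/C([Cu])=C(\C)CC/C=C(/C)CCC1OCCO1 | intermediate
11 | methyl (2E,6Z)-9-(1,3-dioxolan-2-yl)-3,7-dimethylnona-2,6-dienoate | COC(=O)/C=C(\C)CC/C=C(/C)CCC1OCCO1 | intermediate
12 | methyl (2E)-5-[(2R,3S)-3-[2-(1,3-dioxolan-2-yl)ethyl]-3-methyloxiran-2-yl]-3-methylpent-2-enoate | COC(=O)/C=C(\C)CC[C@H]1O[C@@]1(C)CCC2OCCO2 | intermediate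
13 | (2E)-5-[(2R,3S)-3-[2-(1,3-dioxolan-2-yl)ethyl]-3-methyloxiran-2-yl]-3-methylpent-2-en-1-ol | OC/C=C(\C)CC[C@H]1O[C@@]1(C)CCC2OCCO2 | intermediate
14 | (2E)-5-[(2R,3S)-3-[2-(1,3-dioxolan-2-yl)ethyl]-3-methyloxiran-2-yl]-3-methylpent-2-enal | O=C/C=C(\C)CC[C@H]1O[C@@]1(C)CCC2OCCO2 | intermediate
15 | but-2-yn-1-ol | CC#CCO | starting material
16 | (2Z)-3-(triethylsilyl)but-2-en-1-ol | C/C(=C/CO)[Si](CC)(CC)CC | intermediate
17 | [(2Z)-4-bromobut-2-en-2-yl]triethylsilane | C/C(=C/CBr)[Si](CC)(CC)CC | intermediate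
18 | methyl prop-2-ynoate | C#CC(=O)OC | starting material
19 | methyl (5Z)-6-(triethylsilyl)hept-5-en-2-ynoate | COC(=O)C#CC/C=C(/C)[Si](CC)(CC)CC | intermediate
20 | methyl (2E,5Z)-2-(diisobutylalumanyl)-6-(triethylsilyl)hepta-2,5-dienoate | COC(=O)/C(=C\C/C=C(/C)[Si](CC)(CC)CC)[Al](CC(C)C)CC(C)C | intermediate
21 | methyl (2Z,5Z)-2-(hydroxymethyl)-6-(triethylsilyl)hepta-2,5-dienoate | COC(=O)/C(CO)=C\C/C=C(/C)[Si](CC)(CC)CC | intermediate
22 | methyl (2E,5Z)-2-(bromomethyl)-6-(triethylsilyl)hepta-2,5-dienoate | COC(=O)/C(CBr)=C\C/C=C(/C)[Si](CC)(CC)CC | intermediate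
23 | methyl (3S,4S,5E)-8-[(2R,3S)-3-[2-(1,3-dioxolan-2-yl)ethyl]-3-methyloxiran-2-yl]-6-methyl-2-methylidene-3-[(2Z)-3-(triethylsilyl)but-2-en-1-yl]-4-[(trimethylsilyl)oxy]oct-5-enoate | COC(=O)C(=C)[C@H](C/C=C(/C)[Si](CC)(CC)CC)[C@@H](O[Si](C)(C)C)/C=C(\C)CC[C@H]1O[C@@]1(C)CCC2OCCO2 | intermediate
24 | (4S,5S)-5-[(1E)-4-[(2R,3S)-3-[2-(1,3-dioxolan-2-yl)ethyl]-3-methyloxiran-2-yl]-2-methylbut-1-en-1-yl]-3-methylidene-4-[(2Z)-3-(triethylsilyl)but-2-en-1-yl]oxolan-2-one | C=C1C(=O)O[C@@H](/C=C(\C)CC[C@H]2O[C@@]2(C)CCC3OCCO3)[C@H]1C/C=C(/C)[Si](CC)(CC)CC | intermediate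
25 | (4S,5S)-5-[(1E,5R,6R)-8-(1,3-dioxolan-2-yl)-6-hydroperoxy-5-hydroxy-2,6-dimethyloct-1-en-1-yl]-3-methylidene-4-[(2Z)-3-(triethylsilyl)but-2-en-1-yl]oxolan-2-one | C=C1C(=O)O[C@@H](/C=C(\C)CC[C@@H](O)[C@](C)(OO)CCC2OCCO2)[C@H]1C/C=C(/C)[Si](CC)(CC)CC | intermediate
26 | (4S,5S)-5-[(1E)-2-methyl-4-[(1R,4S,6R)-1-methyl-2,3,5-trioxabicyclo[2.2.2]octan-6-yl]but-1-en-1-yl]-3-methylidene-4-[(2Z)-3-(triethylsilyl)but-2-en-1-yl]oxolan-2-one | C=C1C(=O)O[C@@H](/C=C(\C)CC[C@H]2O[C@@H]3CC[C@@]2(C)OO3)[C@H]1C/C=C(/C)[Si](CC)(CC)CC | intermediate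
27 | (4S,5S)-5-[(1E,5R)-5-acetoxy-5-[(3R)-6-acetoxy-3-methyl-1,2-dioxan-3-yl]-2-methylpent-1-en-1-yl]-3-methylidene-4-[(2Z)-3-(triethylsilyl)but-2-en-1-yl]oxolan-2-one (both C11 epimers) | C=C1C(=O)O[C@@H](/C=C(\C)CC[C@@H](OC(C)=O)[C@@]2(C)CCC(OC(C)=O)OO2)[C@H]1C/C=C(/C)[Si](CC)(CC)CC | intermediate
28 | (1S,2S,3E,7R,8R,11S,12Z)-7-acetoxy-8,11-epidioxycembra-3,12,15(17)-trien-16,2-olide (CNP0238885.8) | C=C1C(=O)O[C@H]2/C=C(\C)CC[C@@H](OC(C)=O)[C@@]3(C)CC[C@H](OO3)/C(C)=C\C[C@@H]12 | target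

**Step count**

Total steps: 14. Longest linear sequence: 9 steps (1–6, then 12, 13, 14).

**Three steps most likely to fail**

1. Step 14 (the new macrocyclisation). Risks are the low nucleophilicity of the vinylsilane, attack through C13 instead of C12, and proton loss from the peroxycarbenium ion. The fallback uses known chemistry, sets out from 24 and comes back at 28. N-Iodosuccinimide in MeCN/ClCH2CN exchanges silicon for iodine with retention to give the Z-vinyl iodide F1. LiBF4 in wet MeCN unmasks the aldehyde F2. NiCl2/CrCl2 (Nozaki–Hiyama–Kishi) closes the 14-membered ring to the allylic alcohol F3. Dess–Martin periodinane gives the Z-enone F4. H2O2/H3PMo12O40 then camphorsulfonic acid (the same oxirane ring expansion, now transannular, with the ketone as acetal carbon) gives the bridged peroxyketal F5. Et3SiH/BF3·OEt2 (ionic reduction of the peroxyketal, hydride entering anti to the departing C7 oxygen) gives the 7-hydroxy peroxide F6, and Ac2O/pyridine/DMAP gives 28.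

2. Step 12. Risks are the level of induction with a γ-substituted bromide (the ligand antipode that leads to 24 would be chosen by experiment) and the tolerance of the epoxide to Me3SiCl. The fallback sets out from 22 and comes back at 24. Pd2(dba)3-catalysed borylation of 22 with B2pin2 gives the allylboronate F7 (thermodynamic isomer, chain cis to CH2B). Its allylboration of 14, catalysed by (R)-3,3'-bis(2,4,6-triisopropylphenyl)-1,1'-binaphthyl-2,2'-diyl hydrogen phosphate, passes a closed chair transition state (syn adduct), and the borate lactonises to 24.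

3. Step 13. Risks are the regiochemistry and inversion at C8, the acid-sensitive lactone and vinylsilane, and incomplete acetal exchange. The fallback sets out from 24 and comes back at 26. LiBF4 in wet MeCN unmasks the aldehyde F8. Anhydrous H2O2 adds to it to give the hydroperoxy hemiacetal, and camphorsulfonic acid then lets the tethered OOH open the epoxide 6-exo at C8 (inversion) and close the acetal to 26.

**Further compounds**

F1 | step 14 | (4S,5S)-5-[(1E)-4-[(2R,3S)-3-[2-(1,3-dioxolan-2-yl)ethyl]-3-methyloxiran-2-yl]-2-methylbut-1-en-1-yl]-4-[(2Z)-3-iodobut-2-en-1-yl]-3-methylideneoxolan-2-one (Z-vinyl iodide) | C=C1C(=O)O[C@@H](/C=C(\C)CC[C@H]2O[C@@]2(C)CCC3OCCO3)[C@H]1C/C=C(/C)I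
F2 | step 14 | (4S,5S)-4-[(2Z)-3-iodobut-2-en-1-yl]-5-[(1E)-2-methyl-4-[(2R,3S)-3-methyl-3-(3-oxopropyl)oxiran-2-yl]but-1-en-1-yl]-3-methylideneoxolan-2-one (aldehyde) | C=C1C(=O)O[C@@H](/C=C(\C)CC[C@H]2O[C@@]2(C)CCC=O)[C@H]1C/C=C(/C)I
F3 | step 14 | (1S,2S,3E,7R,8S,12Z)-7,8-epoxy-11-hydroxycembra-3,12,15(17)-trien-16,2-olide, both C11 epimers (allylic alcohol) | C=C1C(=O)O[C@H]2/C=C(\C)CC[C@H]3O[C@@]3(C)CCC(O)/C(C)=C\C[C@@H]12
F4 | step 14 | (1S,2S,3E,7R,8S,12Z)-7,8-epoxy-11-oxocembra-3,12,15(17)-trien-16,2-olide (Z-enone) | C=C1C(=O)O[C@H]2/C=C(\C)CC[C@H]3O[C@@]3(C)CCC(=O)/C(C)=C\C[C@@H]12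
F5 | step 14 | (1S,2S,3E,7R,8R,11R,12Z)-7,11-epoxy-8,11-epidioxycembra-3,12,15(17)-trien-16,2-olide (bridged peroxyketal) | C=C1C(=O)O[C@H]2/C=C(\C)CC[C@H]3O[C@@]4(CC[C@@]3(C)OO4)/C(C)=C\C[C@@H]12
F6 | step 14 | (1S,2S,3E,7R,8R,11S,12Z)-8,11-epidioxy-7-hydroxycembra-3,12,15(17)-trien-16,2-olide (7-hydroxy peroxide) | C=C1C(=O)O[C@H]2/C=C(\C)CC[C@@H](O)[C@@]3(C)CC[C@H](OO3)/C(C)=C\C[C@@H]12
F7 | step 12 | methyl (2E,5Z)-2-[(4,4,5,5-tetramethyl-1,3,2-dioxaborolan-2-yl)methyl]-6-(triethylsilyl)hepta-2,5-dienoate (allylboronate) | COC(=O)/C(CB1OC(C)(C)C(C)(C)O1)=C/C/C=C(/C)[Si](CC)(CC)CC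
F8 | step 13 | (4S,5S)-5-[(1E)-2-methyl-4-[(2R,3S)-3-methyl-3-(3-oxopropyl)oxiran-2-yl]but-1-en-1-yl]-3-methylidene-4-[(2Z)-3-(triethylsilyl)but-2-en-1-yl]oxolan-2-one (aldehyde) | C=C1C(=O)O[C@@H](/C=C(\C)CC[C@H]2O[C@@]2(C)CCC=O)[C@H]1C/C=C(/C)[Si](CC)(CC)CC
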